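**Retrosynthetic overview**

- Feature: the cyclobutane ring C1–C4 carries aroyl carbons on C1 and C3 and phenyls on C2 and C4. It is read as a 2,5-diphenylcyclohexane-1,4-dione whose two ring carbonyl carbons have been pushed out to become the exocyclic carbonyl carbons.
- 15 ⇒ diacid 12 + 2 × resorcinol 13 (two aryl–CO bonds by Friedel–Crafts C-acylation); 12 ⇒ all-trans diester 11.
- 11 ⇒ cis-bis(diazo) dione 7 + 2 × methanol 8: a twofold Wolff contraction forms C1–C2 and C3–C4. The only ring of the target is made here, six → five → four.
- 7 ⇒ 2,5-diphenylcyclohexane-1,4-dione 4 (double formylation, deformylative diazo transfer) ⇒ dimethyl succinylsuccinate 1 + diphenyliodonium triflate 2 (double α-phenylation, double dealkoxycarbonylation).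

Key step: step 5

Assumption: the SMILES encodes the achiral all-trans (1α,2β,3α,4β) isomer (aroyls cis to each other, phenyls cis to each other, every vicinal pair trans), so racemic intermediates suffice and only relative configuration has to be controlled.

**Route**

Step 1
Reactants: 1 dimethyl 2,5-dioxocyclohexane-1,4-dicarboxylate (dimethyl succinylsuccinate); 2 diphenyliodonium triflate (Ph2IOTf)
Product: 3 dimethyl 2,5-dioxo-1,4-diphenylcyclohexane-1,4-dicarboxylate (cis/trans mixture)
Conditions: t-BuOK (2.1 equiv), DMF, 0 °C; then 2 (2.2 equiv), 0 °C → rt, Ar
Reagents that add atoms: none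
Why: C-arylation of the two stabilised β-keto ester enolates by ligand exchange and ligand coupling at the trivalent iodine of a diaryliodonium salt is a known way to quaternary α-aryl β-keto esters, and the cis/trans mixture at the two new quaternary centres is of no consequence because both ester groups are removed in step 2.

Step 2
Reactants: 3 dimethyl 2,5-dioxo-1,4-diphenylcyclohexane-1,4-dicarboxylate
Product: 4 2,5-diphenylcyclohexane-1,4-dione (cis/trans mixture, interconverting by enolisation)
Conditions: AcOH, 6 M aq. HCl, reflux, Ar
Reagents that add atoms: none
Why: Acid hydrolysis of the two β-keto esters followed by decarboxylation of the β-keto acids is the standard dealkoxycarbonylation of α-aryl β-keto esters, and exclusion of air prevents dehydrogenation of the 1,4-dione to the hydroquinone.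

Step 3
Reactants: 4 2,5-diphenylcyclohexane-1,4-dione
Product: 5 3,6-bis(hydroxymethylene)-2,5-diphenylcyclohexane-1,4-dione (chelated enol form, cis/trans mixture)
Conditions: NaH (5 equiv), HCO2Et (excess), EtOH (cat.), THF, 0 °C → rt, Ar; then cold 1 M HCl
Reagents that add atoms: ethyl formate, CCOC=O
Why: In this crossed Claisen formylation each ketone is formylated at its CH2 rather than at its CHPh, because only the CH2 adduct can be drained off as a stable β-keto aldehyde enolate while formylation at the tertiary benzylic carbon is reversible.

Step 4
Reactants: 5 3,6-bis(hydroxymethylene)-2,5-diphenylcyclohexane-1,4-dione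
Product: 7 cis-3,6-bis(diazo)-2,5-diphenylcyclohexane-1,4-dione (racemic), via equilibrating bis(diazo) dione diastereomers 6 (not isolated)
Conditions: p-ABSA (2.2 equiv), Et3N (3 equiv), MeCN, −10 °C → rt, dark; SiO2 chromatography; the trans-enriched remainder of 6 is put back under Et3N/MeCN (rt) and chromatographed again
Reagents that add atoms: 4-acetamidobenzenesulfonyl azide (p-ABSA), CC(=O)Nc1ccc(cc1)S(=O)(=O)N=[N+]=[N-]
Why: In this Regitz deformylative diazo transfer each hydroxymethylene ketone enolate attacks the sulfonyl azide and the adduct fragments with loss of the formyl group as the N-formyl sulfonamide; the two CHPh centres of the bis(diazo) dione 6 so formed epimerise through the enol under Et3N, so its cis and trans forms interconvert (allylic strain against the flanking C=O and C=N2 groups is expected to hold each phenyl pseudo-axial on the boat-shaped ring and so to favour the cis form), the chiral cis isomer 7 is taken off on silica (it is the only isomer expected to split on a chiral stationary phase, which secures the assignment), and renewed equilibration of the remainder draws the rest of 6 into 7.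

Step 5
Reactants: 7 cis-3,6-bis(diazo)-2,5-diphenylcyclohexane-1,4-dione; 8 methanol (solvent; two molecules are taken up, one by each ketene)
Product: 11 dimethyl (1α,2β,3α,4β)-2,4-diphenylcyclobutane-1,3-dicarboxylate (all-trans meso isomer), via diazo keto ester 9 (not isolated), via kinetic diester epimers 10 (not isolated)
Conditions: hν (medium-pressure Hg lamp, Pyrex filter, λ > 300 nm), 8 (MeOH, degassed, solvent, large excess; 0.01 M in 7), 0 °C; then NaOMe (0.2 equiv), 50 °C; AcOH quench
Reagents that add atoms: methanol (the second molecule, which esterifies the second ketene), CO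
Why: Excitation of each s-cis-locked ring diazo ketone expels N2 with a concerted 1,2-shift of the ring carbon on the far side of the carbonyl (the phenyl-bearing CH) to the diazo carbon, and one molecule of methanol captures each resulting ketene as a methyl ester, two molecules in all; this is the photochemical Wolff ring contraction of cyclic 2-diazo ketones, known for six-to-five and for five-to-four cases and applied here twice to one ring. The first shift forms C1–C2 and leaves diazo cyclopentanone 9 and the second forms C3–C4, so the cyclobutane is closed by two successive ring contractions (six to five to four) and not by a cyclisation, the two former ring carbonyl carbons ending as the exocyclic ester carbons. C2 and C4 migrate with retention and neutral methanol does not epimerise the still enolisable phenyl centre of 9 before it moves, so the cis relation of the phenyls in 7 is carried unchanged into the ring. C1 and C3 arise by protonation of the ketene-derived ester enols, expected mainly from the face away from the phenyls, which gives the mixture 10; NaOMe then equilibrates only these two α-ester centres to the isomer with each ester trans to both flanking phenyls, the thermodynamic minimum with all four substituents pseudo-equatorial, while the ring bonds lie near the nodal plane of the exocyclic enolate, which disfavours retro-Michael opening. The selectivity required is Wolff shift over 1,2-hydrogen migration to the enedione and over O–H insertion into methanol, and the locked s-cis geometry, direct unsensitised irradiation and high dilution in neat methanol favour the concerted shift. Both enantiomers of racemic 7 converge on the same achiral product.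

Step 6
Reactants: 11 dimethyl (1α,2β,3α,4β)-2,4-diphenylcyclobutane-1,3-dicarboxylate
Product: 12 (1α,2β,3α,4β)-2,4-diphenylcyclobutane-1,3-dicarboxylic acid (ε-truxillic acid)
Conditions: KOH (6 equiv), MeOH/H2O, reflux; then 2 M HCl
Reagents that add atoms: potassium hydroxide (KOH; the hydroxide oxygen ends in the carboxyl group), [K+].[OH-]
Why: Saponification by acyl–oxygen cleavage leaves C1 and C3 untouched, since they already sit in the thermodynamic all-trans arrangement and the carboxylates formed are not enolised further.

Step 7
Reactants: 12 (1α,2β,3α,4β)-2,4-diphenylcyclobutane-1,3-dicarboxylic acid; 13 resorcinol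
Product: 15 CNP0398987.1, [(1α,2β,3α,4β)-2,4-diphenylcyclobutane-1,3-diyl]bis[(2,4-dihydroxyphenyl)methanone], via difluoroboron chelate 14 (not isolated)
Conditions: 13 (5 equiv), BF3·OEt2 (neat), 85 °C, Ar; then aq. NaOAc, MeOH, 60 °C
Reagents that add atoms: none
Why: In this Friedel–Crafts (Nencki-type) C-acylation BF3 activates each carboxyl group and resorcinol is acylated at C4, ortho to one hydroxyl and para to the other, the ortho-hydroxy ketone being held as its difluoroboron chelate until hydrolysis; each carboxyl is trans to both neighbouring phenyls, so closure onto a phenyl ring is geometrically disfavoured, and the ketone α-centres C1 and C3 remain in the all-trans arrangement, which is also the thermodynamic one.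

**Compound list**

1 | dimethyl 2,5-dioxocyclohexane-1,4-dicarboxylate (dimethyl succinylsuccinate) | COC(=O)C1CC(=O)C(C(=O)OC)CC1=O | starting material
2 | diphenyliodonium triflate (Ph2IOTf) | [O-]S(=O)(=O)C(F)(F)F.c1ccc([I+]c2ccccc2)cc1 | starting material
3 | dimethyl 2,5-dioxo-1,4-diphenylcyclohexane-1,4-dicarboxylate (both diastereomers, used as the mixture) | COC(=O)C1(c2ccccc2)CC(=O)C(C(=O)OC)(c2ccccc2)CC1=O | intermediate
4 | 2,5-diphenylcyclohexane-1,4-dione (both diastereomers, interconverting) | O=C1CC(c2ccccc2)C(=O)CC1c1ccccc1 | intermediate
5 | 3,6-bis(hydroxymethylene)-2,5-diphenylcyclohexane-1,4-dione (both diastereomers, enol tautomers) | O=C1C(=CO)C(c2ccccc2)C(=O)C(=CO)C1c1ccccc1 | intermediate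
6 | 3,6-bis(diazo)-2,5-diphenylcyclohexane-1,4-dione (cis/trans mixture, interconverting under Et3N in step 4) | [N-]=[N+]=C1C(=O)C(c2ccccc2)C(=[N+]=[N-])C(=O)C1c1ccccc1 | intermediate
7 | cis-3,6-bis(diazo)-2,5-diphenylcyclohexane-1,4-dione (racemic, one enantiomer drawn) | [N-]=[N+]=C1C(=O)[C@@H](c2ccccc2)C(=[N+]=[N-])C(=O)[C@H]1c1ccccc1 | intermediate
8 | methanol | CO | starting material
9 | methyl 4-diazo-3-oxo-2,5-cis-diphenylcyclopentane-1-carboxylate (racemic, C1 epimers) | COC(=O)C1[C@H](c2ccccc2)C(=[N+]=[N-])C(=O)[C@@H]1c1ccccc1 | intermediate
10 | dimethyl 2,4-cis-diphenylcyclobutane-1,3-dicarboxylate (kinetic mixture of C1 and C3 epimers) | COC(=O)C1[C@H](c2ccccc2)C(C(=O)OC)[C@@H]1c1ccccc1 | intermediate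
11 | dimethyl (1α,2β,3α,4β)-2,4-diphenylcyclobutane-1,3-dicarboxylate (all-trans, meso) | COC(=O)[C@H]1[C@H](c2ccccc2)[C@@H](C(=O)OC)[C@@H]1c1ccccc1 | intermediate
12 | (1α,2β,3α,4β)-2,4-diphenylcyclobutane-1,3-dicarboxylic acid (ε-truxillic acid) | OC(=O)[C@H]1[C@H](c2ccccc2)[C@@H](C(=O)O)[C@@H]1c1ccccc1 | intermediate
13 | resorcinol | Oc1cccc(O)c1 | starting material
14 | bis(difluoroboron) chelate of 15 (each ortho-hydroxy ketone bound to BF2) | F[B-]1(F)Oc2cc(O)ccc2C(=[O+]1)[C@H]3[C@H](c4ccccc4)[C@@H](C5=[O+][B-](F)(F)Oc6cc(O)ccc56)[C@@H]3c7ccccc7 | intermediate
15 | CNP0398987.1, [(1α,2β,3α,4β)-2,4-diphenylcyclobutane-1,3-diyl]bis[(2,4-dihydroxyphenyl)methanone] | O=C(c1ccc(O)cc1O)[C@H]1[C@H](c2ccccc2)[C@@H](C(=O)c2ccc(O)cc2O)[C@@H]1c1ccccc1 | target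

**Step count**

Total steps: 7. Longest linear sequence: 7 steps (1 → 15).

**Steps most likely to fail**

Step 5. Two contractions run on one ring at once. Material can be lost at either site to 1,2-hydrogen migration or to O–H insertion, the more strained five-to-four shift may lag, and any cis/trans leakage in 7 cannot be corrected once both phenyl carbons have migrated.

The fallback is an iterative contraction with a thermodynamic relay; it sets out from 4 and comes back at 9. Compound 4 is formylated once (one equivalent of ethyl formate, NaH) to 3-(hydroxymethylene)-2,5-diphenylcyclohexane-1,4-dione F1. Deformylative diazo transfer then gives 2-diazo-3,6-diphenylcyclohexane-1,4-dione F2, of which either diastereomer serves. Photolysis in methanol contracts the ring, and NaOMe in the same flask equilibrates the keto ester to methyl 1,2-trans-1,5-trans-3-oxo-2,5-diphenylcyclopentane-1-carboxylate F3. Here the ester centre and the phenyl centre next to the ketone relax around the already migrated, fixed phenyl centre, so the phenyls end cis whatever the configuration of F2. Formylation at the only ketone CH2 gives methyl 4-(hydroxymethylene)-3-oxo-2,5-diphenylcyclopentane-1-carboxylate F4, and a second deformylative diazo transfer gives 9 as its all-trans epimer. Compound 9 is then photolysed in methanol and equilibrated as in step 5 to 11. This path also removes the double diazo transfer and the isomer separation of step 4.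

Step 1. The electron-rich dienolate may be oxidised by the iodonium salt in a one-electron process with aromatisation of the ring, phenyl may be delivered to oxygen, or the reaction may stall after the first phenylation.

The fallback moves the aryl transfer from an enolate/onium pair under strong base to an enol/aryllead pair; it sets out from 1 and comes back at 3. Neutral 1 is phenylated at both β-keto ester carbons by ligand coupling at tetravalent lead with PhPb(OAc)3 in pyridine/CHCl3 at 40 °C (Pinhey arylation), with no preformed dienolate and no iodonium oxidant. It makes no new compound (F0).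

Step 7. The second acylation may stop at the hindered carboxyl. The Lewis acid may also epimerise an activated acyl centre, which would then close onto a flanking phenyl ring, or the hot acid may open the cyclobutane.

The fallback transfers the acyl groups with an organometallic reagent under cold, basic conditions; it sets out from 12 and comes back at 15. Diacid 12 is converted (carbonyldiimidazole, then MeNH(OMe)·HCl) into the all-trans bis(N-methoxy-N-methylamide) F5. 2,4-Dimethoxyphenyllithium F6, made from commercial 1-bromo-2,4-dimethoxybenzene and n-BuLi in THF at −78 °C, adds to both amide groups to give the all-trans bis(2,4-dimethoxyphenyl) diketone F7. BBr3 in CH2Cl2 (−78 °C → rt) then removes the four methyl groups to give 15.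

**Further compounds**

F1 | step 5 | 3-(hydroxymethylene)-2,5-diphenylcyclohexane-1,4-dione | O=C1CC(c2ccccc2)C(=O)C(=CO)C1c1ccccc1
F2 | step 5 | 2-diazo-3,6-diphenylcyclohexane-1,4-dione | O=C1CC(c2ccccc2)C(=O)C(=[N+]=[N-])C1c1ccccc1
F3 | step 5 | methyl 1,2-trans-1,5-trans-3-oxo-2,5-diphenylcyclopentane-1-carboxylate (racemic) | COC(=O)[C@H]1[C@H](c2ccccc2)C(=O)C[C@@H]1c1ccccc1
F4 | step 5 | methyl 4-(hydroxymethylene)-3-oxo-2,5-diphenylcyclopentane-1-carboxylate (all-trans, racemic) | COC(=O)[C@H]1[C@H](c2ccccc2)C(=O)C(=CO)[C@@H]1c1ccccc1
F0 | step 1 | none | none
F5 | step 7 | (1α,2β,3α,4β)-N1,N3-dimethoxy-N1,N3-dimethyl-2,4-diphenylcyclobutane-1,3-dicarboxamide | CON(C)C(=O)[C@H]1[C@H](c2ccccc2)[C@@H](C(=O)N(C)OC)[C@@H]1c1ccccc1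
F6 | step 7 | 2,4-dimethoxyphenyllithium | [Li]c1ccc(OC)cc1OC
F7 | step 7 | [(1α,2β,3α,4β)-2,4-diphenylcyclobutane-1,3-diyl]bis[(2,4-dimethoxyphenyl)methanone] | COc1ccc(C(=O)[C@H]2[C@H](c3ccccc3)[C@@H](C(=O)c3ccc(OC)cc3OC)[C@@H]2c2ccccc2)c(OC)c1
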